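**Retrosynthetic overview**
- The target is a 4-hydroxy-4-substituted cyclohexanone. A benzyloxycarbonyl group and a chlorine on the ketone α-carbon (ring C3) are carried as activating and blocking groups and are removed last by hydrogenolysis and decarboxylation.
- The strategy rests on this feature: ring C3 (α to the C4 ketone) and ring C2 (the CH2 end of a C1=C2 alkene in the open-chain form) are both nucleophilic carbons, and the oxygen on C1 stands 1,3 to the palmitate oxygen across the CH2CH2 arm, so the ester carbonyl can deliver oxygen to C1.
- Key disconnection: the C2–C3 bond (oxidative radical union, closing the only ring in a 6-endo mode) and the C1–O bond (cation captured by the palmitate carbonyl, then water).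
- The open-chain chloro keto ester comes from an aldehyde by Roskamp homologation with benzyl diazoacetate, followed by α-chlorination.
- The aldehyde comes from Negishi coupling of 3-bromobut-3-enyl palmitate with a dioxolane-bearing alkylzinc bromide, then acetal hydrolysis.

Key step: step 6

Remark: the target has no stereocentre (its carbinol carbon carries two identical ring arms), so no stereocontrol is needed; 3-bromobut-3-en-1-ol, the THF solution of [2-(1,3-dioxolan-2-yl)ethyl]zinc bromide and benzyl diazoacetate are taken as purchased materials.

**Route**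

Step 1
Reactants: 1 3-bromobut-3-en-1-ol; 2 hexadecanoyl chloride (palmitoyl chloride)
Product: 3 3-bromobut-3-en-1-yl hexadecanoate
Conditions: Et3N, DMAP (cat.), CH2Cl2, 0 °C → rt
Reagents that add atoms: none
Why: DMAP-catalysed esterification (nucleophilic acyl substitution) of an unhindered primary alcohol by an acid chloride; the vinyl bromide is inert here and no stereocentre is formed.

Step 2
Reactants: 3 3-bromobut-3-en-1-yl hexadecanoate; 4 [2-(1,3-dioxolan-2-yl)ethyl]zinc bromide (solution in THF)
Product: 5 5-(1,3-dioxolan-2-yl)-3-methylidenepentyl hexadecanoate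
Conditions: PdCl2(dppf) (5 mol %), THF, 50 °C
Reagents that add atoms: none
Why: Negishi sp2–sp3 cross-coupling, in which zerovalent palladium formed from PdCl2(dppf) inserts into the vinyl C–Br bond, the alkylzinc bromide transmetalates without touching the ester or the dioxolane, and the wide bite angle of dppf favours reductive elimination over β-hydride loss; no stereocentre is formed.

Step 3
Reactants: 5 5-(1,3-dioxolan-2-yl)-3-methylidenepentyl hexadecanoate
Product: 6 3-methylidene-6-oxohexyl hexadecanoate
Conditions: 1 M aq HCl, THF, rt
Reagents that add atoms: water, O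
Why: acid-catalysed acetal hydrolysis; dilute aqueous acid at room temperature should cleave the dioxolane while leaving the palmitate ester and the 1,1-disubstituted alkene, which needs stronger acid to migrate or hydrate.

Step 4
Reactants: 6 3-methylidene-6-oxohexyl hexadecanoate; 7 benzyl diazoacetate
Product: 8 benzyl 8-(hexadecanoyloxy)-6-methylidene-3-oxooctanoate
Conditions: SnCl2 (10 mol %), CH2Cl2, rt
Reagents that add atoms: none
Why: Roskamp reaction, in which SnCl2 (divalent tin) activates the aldehyde for attack by the diazo carbon and a 1,2-hydride shift with loss of N2 gives the β-keto ester under near-neutral conditions that spare the alkene and the palmitate.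

Step 5
Reactants: 8 benzyl 8-(hexadecanoyloxy)-6-methylidene-3-oxooctanoate
Product: 9 benzyl 2-chloro-8-(hexadecanoyloxy)-6-methylidene-3-oxooctanoate (racemic)
Conditions: NCS (1.0 equiv), Mg(ClO4)2 (10 mol %), EtOAc, 0 °C → rt
Reagents that add atoms: N-chlorosuccinimide, O=C1CCC(=O)N1Cl
Why: electrophilic α-chlorination of the magnesium-chelated enol of the 1,3-dicarbonyl unit, where one equivalent of reagent should react at the doubly activated C2 far faster than at the isolated alkene; the new C2 stereocentre is racemic and is erased when C2 becomes a radical in step 6.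

Step 6
Reactants: 9 benzyl 2-chloro-8-(hexadecanoyloxy)-6-methylidene-3-oxooctanoate
Product: 12 benzyl 1-chloro-5-[2-(hexadecanoyloxy)ethyl]-5-hydroxy-2-oxocyclohexane-1-carboxylate (mixture of racemic diastereomers), via dioxanylium acetate 10 (not isolated), via hemiorthoester 11 (not isolated)
Conditions: Mn(OAc)3·2H2O (2.2 equiv), degassed AcOH/H2O (19:1), argon, 40 °C
Reagents that add atoms: water, O
Why: Proposed new method: trivalent manganese (Mn(OAc)3) oxidises the enol of 9 by one electron to the electrophilic radical at the chlorine-bearing carbon, which adds to the CH2 terminus of the 1,1-disubstituted alkene; a second equivalent of Mn(OAc)3 oxidises the resulting tertiary radical to the cation, the palmitate carbonyl oxygen captures it by closing the six-membered spiro 1,3-dioxan-2-ylium ion 10, and water adds at the acyl carbon to give hemiorthoester 11, which opens to the tertiary alcohol and the more stable primary ester. The closest known reaction type is the Mn(OAc)3-mediated oxidative 6-endo radical cyclisation of α-chloro unsaturated β-keto esters with cationic termination; what is new is ending it by neighbouring-ester capture through a six-membered dioxanylium ion so that a hydroxyl is installed. The one ring, the cyclohexanone, closes 6-endo-trig, favoured over 5-exo because the ketone carbonyl lies inside the forming ring and attack at the unsubstituted alkene carbon gives a tertiary instead of a primary radical. The two new stereocentres (the carbon bearing Cl and CO2Bn, and the carbinol carbon) form without control, which is harmless because neither is stereogenic after step 7. The step needs cation capture by the palmitate to outrun proton loss, acetate capture and capture by the ring benzyl ester: omitting Cu(OAc)2 avoids oxidative elimination, water in the medium drains the dioxanylium ion irreversibly, and the chair-like six-membered ion on a free chain is less strained than the bridged lactone the ring ester would have to form. The chlorine blocks enolisation of 12, so the product should not be oxidised further.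

Step 7
Reactants: 12 benzyl 1-chloro-5-[2-(hexadecanoyloxy)ethyl]-5-hydroxy-2-oxocyclohexane-1-carboxylate
Product: 14 2-(1-hydroxy-4-oxocyclohexyl)ethyl hexadecanoate, via keto acid 13 (not isolated)
Conditions: H2 (1 atm), Pd/C (10 %), NaOAc (1.5 equiv), EtOAc/EtOH, rt; filter, wash with dilute aq citric acid; toluene, 50 °C
Reagents that add atoms: none
Why: catalytic hydrogenolysis on Pd/C should cleave the benzyl C–O bond and the activated tertiary C–Cl bond flanked by two carbonyl groups (NaOAc takes up the HCl), and the resulting β-keto acid decarboxylates through the usual six-membered transition state on warming; both stereocentres of 12 vanish, leaving the achiral target.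

**Compound list**
1 | 3-bromobut-3-en-1-ol | OCCC(Br)=C | starting material
2 | hexadecanoyl chloride (palmitoyl chloride) | CCCCCCCCCCCCCCCC(=O)Cl | starting material
3 | 3-bromobut-3-en-1-yl hexadecanoate | CCCCCCCCCCCCCCCC(=O)OCCC(Br)=C | intermediate
4 | [2-(1,3-dioxolan-2-yl)ethyl]zinc bromide | Br[Zn]CCC1OCCO1 | starting material
5 | 5-(1,3-dioxolan-2-yl)-3-methylidenepentyl hexadecanoate | CCCCCCCCCCCCCCCC(=O)OCCC(=C)CCC1OCCO1 | intermediate
6 | 3-methylidene-6-oxohexyl hexadecanoate | CCCCCCCCCCCCCCCC(=O)OCCC(=C)CCC=O | intermediate
7 | benzyl diazoacetate | [N-]=[N+]=CC(=O)OCc1ccccc1 | starting material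
8 | benzyl 8-(hexadecanoyloxy)-6-methylidene-3-oxooctanoate | CCCCCCCCCCCCCCCC(=O)OCCC(=C)CCC(=O)CC(=O)OCc1ccccc1 | intermediate
9 | benzyl 2-chloro-8-(hexadecanoyloxy)-6-methylidene-3-oxooctanoate (racemic) | CCCCCCCCCCCCCCCC(=O)OCCC(=C)CCC(=O)C(Cl)C(=O)OCc1ccccc1 | intermediate
10 | benzyl 8-chloro-9-oxo-2-pentadecyl-1,3-dioxaspiro[5.5]undec-1-en-1-ium-8-carboxylate acetate (spiro 1,3-dioxan-2-ylium ion whose C4 is the former tertiary carbon of the new ring) | CCCCCCCCCCCCCCCC1=[O+]C2(CCO1)CCC(=O)C(Cl)(C2)C(=O)OCc3ccccc3.CC(=O)[O-] | intermediate
11 | benzyl 8-chloro-2-hydroxy-9-oxo-2-pentadecyl-1,3-dioxaspiro[5.5]undecane-8-carboxylate (hemiorthoester) | CCCCCCCCCCCCCCCC1(O)OCCC2(O1)CCC(=O)C(Cl)(C2)C(=O)OCc3ccccc3 | intermediate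
12 | benzyl 1-chloro-5-[2-(hexadecanoyloxy)ethyl]-5-hydroxy-2-oxocyclohexane-1-carboxylate (mixture of racemic diastereomers) | CCCCCCCCCCCCCCCC(=O)OCCC1(O)CCC(=O)C(Cl)(C1)C(=O)OCc2ccccc2 | intermediate
13 | 5-[2-(hexadecanoyloxy)ethyl]-5-hydroxy-2-oxocyclohexane-1-carboxylic acid | CCCCCCCCCCCCCCCC(=O)OCCC1(O)CCC(=O)C(C1)C(=O)O | intermediate
14 | 2-(1-hydroxy-4-oxocyclohexyl)ethyl hexadecanoate | CCCCCCCCCCCCCCCC(=O)OCCC1(O)CCC(=O)CC1 | target

**Step count**
Total steps: 7. Longest linear sequence: 7 steps (1 → 3 → 5 → 6 → 8 → 9 → 12 → 14).

**Steps most likely to fail**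

Step 6 (carries the proposed new method). The tertiary cation may lose a proton, be taken by acetate, or be taken by the carbonyl of the ring benzyl ester with loss of the benzyl group, before the palmitate carbonyl reaches it. Fallback, setting out from 9 and returning at 12: 9 would be cyclised under the established conditions with Mn(OAc)3·2H2O and Cu(OAc)2·H2O (divalent copper) in AcOH. There the tertiary radical undergoes oxidative elimination, giving a mixture of the alkenes benzyl 1-chloro-5-[2-(hexadecanoyloxy)ethyl]-2-oxocyclohex-4-ene-1-carboxylate F1, benzyl 1-chloro-3-[2-(hexadecanoyloxy)ethyl]-6-oxocyclohex-2-ene-1-carboxylate F2 and benzyl 1-chloro-5-[2-(hexadecanoyloxy)ethylidene]-2-oxocyclohexane-1-carboxylate F3. The unseparated mixture would then be submitted to Mukaiyama hydration (Co(acac)2 cat., PhSiH3, O2, THF, rt). Markovnikov delivery of hydroxyl places the oxygen on the same ring carbon from all three isomers, so they should converge on 12. Any loss of chlorine in this hydration would be harmless, since chlorine is removed in step 7.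

Step 7. Hydrogenolysis of the tertiary C–Cl bond may stall once the benzyl group is gone, or the keto acid may lactonise onto the tertiary hydroxyl before it decarboxylates. Fallback, setting out from 12 and returning at 13: the chlorine would first be removed by dissolving-metal reduction (Zn dust, AcOH, rt) to give benzyl 5-[2-(hexadecanoyloxy)ethyl]-5-hydroxy-2-oxocyclohexane-1-carboxylate F4. Hydrogenolysis of the benzyl ester alone (H2, Pd/C, EtOAc, rt) would then give keto acid 13, which is decarboxylated as in step 7.

Step 5. Over-chlorination at C2 or electrophilic attack of the chlorinating agent on the 1,1-disubstituted alkene may erode the monochloride. Fallback, setting out from 6 and returning at 9 (steps 4 and 5 are bypassed): aldehyde 6 would be oxidised by the Pinnick method (NaClO2, NaH2PO4, excess 2-methylbut-2-ene, tBuOH/H2O) to 6-(hexadecanoyloxy)-4-methylidenehexanoic acid F5. This would be activated with 1,1'-carbonyldiimidazole in THF as 6-(1H-imidazol-1-yl)-3-methylidene-6-oxohexyl hexadecanoate F6. F6 would be added at −78 °C to two equivalents of the lithium enolate of benzyl chloroacetate (LiN(SiMe3)2, THF), a crossed Claisen C-acylation that gives 9 directly. The chlorine then arrives with the two-carbon unit and no separate chlorination of the keto ester is needed.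

**Further compounds**
F1 | step 6 | benzyl 1-chloro-5-[2-(hexadecanoyloxy)ethyl]-2-oxocyclohex-4-ene-1-carboxylate | CCCCCCCCCCCCCCCC(=O)OCCC1=CCC(=O)C(Cl)(C1)C(=O)OCc2ccccc2
F2 | step 6 | benzyl 1-chloro-3-[2-(hexadecanoyloxy)ethyl]-6-oxocyclohex-2-ene-1-carboxylate | CCCCCCCCCCCCCCCC(=O)OCCC1=CC(Cl)(C(=O)OCc2ccccc2)C(=O)CC1
F3 | step 6 | benzyl 1-chloro-5-[2-(hexadecanoyloxy)ethylidene]-2-oxocyclohexane-1-carboxylate (E/Z mixture) | CCCCCCCCCCCCCCCC(=O)OCC=C1CCC(=O)C(Cl)(C1)C(=O)OCc2ccccc2
F4 | step 7 | benzyl 5-[2-(hexadecanoyloxy)ethyl]-5-hydroxy-2-oxocyclohexane-1-carboxylate | CCCCCCCCCCCCCCCC(=O)OCCC1(O)CCC(=O)C(C1)C(=O)OCc2ccccc2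
F5 | step 5 | 6-(hexadecanoyloxy)-4-methylidenehexanoic acid | CCCCCCCCCCCCCCCC(=O)OCCC(=C)CCC(=O)O
F6 | step 5 | 6-(1H-imidazol-1-yl)-3-methylidene-6-oxohexyl hexadecanoate | CCCCCCCCCCCCCCCC(=O)OCCC(=C)CCC(=O)n1ccnc1
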